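The synthesis rests on excising the ester carbonyl carbon C1 of the docosanoyl chain as carbon monoxide. C1 lies between C2 of an unbranched, stereocentre-free alkyl chain and the ester oxygen of the 2-arylethyl unit. A linear-selective palladium-catalysed hydroalkoxycarbonylation can therefore forge the C1–C2 and C1–O bonds in a single operation from a terminal C21 alkene, carbon monoxide and a primary alcohol. The alkene partner is henicos-1-ene. The alcohol partner is tyrosol whose phenol on the benzene ring is masked as a benzyl ether, leaving the primary hydroxyl as the only nucleophile. One coupling step supplies the alkene and one hydrogenolysis unmasks the phenol.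

Key step: step 2

Remark: 2-(4-benzyloxyphenyl)ethanol is treated as a purchasable compound.

Step 1
Reactants: 1 1-bromooctadecane; 2 allylmagnesium bromide
Product: 3 henicos-1-ene
Conditions: 2 (1.5 equiv, Et2O solution), Li2CuCl4 (3 mol%), THF, 0 °C to rt; filtration through silica (hexane), then low-temperature recrystallisation from acetone
Reagents that add atoms: none
Why: Kochi-type copper-catalysed sp3–sp3 cross-coupling, in which the allylcopper species formed in the flask displaces the unhindered primary bromide of 1, and because the allyl unit is unsubstituted both of its termini lead to the same terminal alkene, so no regiochemical or stereochemical question arises.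

Step 2
Reactants: 3 henicos-1-ene (1.2 equiv); 4 carbon monoxide; 5 2-(4-benzyloxyphenyl)ethanol (1.0 equiv)
Product: 6 2-(4-benzyloxyphenyl)ethyl docosanoate
Conditions: Pd(OAc)2 (1 mol%), 1,2-bis(di-tert-butylphosphinomethyl)benzene (4 mol%), CH3SO3H (10 mol%), CO (30 bar), toluene, 80 °C; silica chromatography, then recrystallisation
Reagents that add atoms: none
Why: Pd(OAc)2, the diphosphine and CH3SO3H should generate a cationic divalent palladium hydride that adds reversibly to the alkene and walks along the chain; the very bulky chelating di-tert-butylphosphine allows migratory insertion of CO only at the terminal n-alkylpalladium, and the acylpalladium so formed is cleaved by the primary hydroxyl of 5, releasing ester 6 and returning the hydride. The closest known reaction type is the linear-selective hydromethoxycarbonylation of terminal and internal long-chain alkenes with this ligand class, here run with the alcohol as a near-stoichiometric reagent in toluene instead of as the solvent. No ring is closed and no stereocentre is created. The selectivity required is linear over branched carbonylation, which the ligand bulk and the unbranched, unfunctionalised chain of 3 should secure, and any internal henicosene produced by isomerisation is funnelled back to the same linear acyl species. Chemoselectivity at oxygen is built into 5: the phenol is capped as a benzyl ether, which is not cleaved in the absence of hydrogen, so the primary alcohol is the only nucleophile, while the moderate temperature and the low acid loading, buffered by excess phosphine, should protect the ether and the alcohol from acid-promoted side reactions. Alkene 3 is used in slight excess so that 5 is consumed completely and the non-polar surplus is washed off the silica column with hexane.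

Step 3
Reactants: 6 2-(4-benzyloxyphenyl)ethyl docosanoate
Product: 7 2-(4-hydroxyphenyl)ethyl docosanoate
Conditions: H2 (1 atm), 10% Pd/C, EtOAc/THF, rt
Reagents that add atoms: none
Why: Heterogeneous catalytic hydrogenolysis of the benzylic C–O bond of the aryl benzyl ether should release the phenol and toluene, while the ester (whose alkyl C–O bond is homobenzylic, not benzylic), the saturated chain and the arene are inert under one atmosphere of hydrogen at room temperature in a non-alcoholic solvent that excludes transesterification.

Compound list
1 | 1-bromooctadecane (achiral) | CCCCCCCCCCCCCCCCCCBr | starting material
2 | allylmagnesium bromide (achiral) | C=CC[Mg]Br | starting material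
3 | henicos-1-ene (achiral, terminal alkene) | C=CCCCCCCCCCCCCCCCCCCC | intermediate
4 | carbon monoxide | [C-]#[O+] | starting material
5 | 2-(4-benzyloxyphenyl)ethanol (achiral) | OCCc1ccc(OCc2ccccc2)cc1 | starting material
6 | 2-(4-benzyloxyphenyl)ethyl docosanoate (achiral) | CCCCCCCCCCCCCCCCCCCCCC(=O)OCCc1ccc(OCc2ccccc2)cc1 | intermediate
7 | 2-(4-hydroxyphenyl)ethyl docosanoate (achiral) | CCCCCCCCCCCCCCCCCCCCCC(=O)OCCc1ccc(O)cc1 | target

Total step count: 3
Longest linear sequence: 3 steps (1 → 3 → 6 → 7)

Steps most likely to fail

Step 2 carries the main risk. With the alcohol present only in near-stoichiometric amount and diluted in toluene, cleavage of the acylpalladium may become slow. Alkene isomerisation and decay of the catalyst to palladium metal could then outrun carbonylation, and prolonged heating with acid could begin to erode the benzyl ether. The fallback sets out from 3 and separates carbonylation from acyl transfer. Hydromethoxycarbonylation in methanol as solvent (Pd(OAc)2, 1,2-bis(di-tert-butylphosphinomethyl)benzene, CH3SO3H, CO 30 bar, MeOH, 80 °C) should give methyl docosanoate (F1), which can be recrystallised free of any branched isomer. Transesterification of F1 with 5 (Ti(OiPr)4 cat., toluene, reflux, continuous removal of methanol over 4 Å molecular sieves) then comes back to the route at 6.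

Step 1 ranks second. Displacement at the unactivated primary bromide may be slow enough that halogen–magnesium exchange, reduction, elimination and homocoupling compete. The resulting C18 and C36 hydrocarbons would be hard to remove from 3, and the C18 alkene would be carried through the carbonylation as a homologous ester. The fallback sets out from 1 and reverses the polarity of the coupling. Magnesium insertion (Mg turnings, THF, 40 °C) should give octadecylmagnesium bromide (F2). F2 is then allylated with allyl bromide (CuBr·SMe2 5 mol%, THF, 0 °C). The allylic electrophile is far more reactive than an alkyl bromide, and SN2 and SN2' attack give the same alkene, so the sequence comes back to the route at 3.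

Step 3 ranks third. Hydrogenolysis may stall through poisoning of the palladium surface by traces of phosphine carried over from the carbonylation, or through poor solubility of the waxy ester. The fallback sets out from 6 and replaces reduction by Lewis-acid dealkylation: BCl3 (2 equiv) with pentamethylbenzene (3 equiv) as cation scavenger in CH2Cl2 at −78 °C, quenched with aqueous NaHCO3. These conditions are known to spare alkyl esters. The fallback passes through no new compound (F0) and comes back to the route at 7.

Further compounds
F1 | step 2 | methyl docosanoate | CCCCCCCCCCCCCCCCCCCCCC(=O)OC
F2 | step 1 | octadecylmagnesium bromide | CCCCCCCCCCCCCCCCCC[Mg]Br
F0 | step 3 | none | none
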